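**Retrosynthetic overview**

- The strategy rests on the E-trisubstituted C11=C12 alkene (methyl on C11). It lies in the middle of the C6–C18 chain that joins C5 of the 3-methyltetronic acid ring (O1, C2–C5) to C3 of the furan ring, between the C7 and C15 stereocentres.
- Key disconnection: C11–CH3 and C12–C13 are formed together from the terminal alkyne of a silyl-capped C5–C12 diyne, Me3Al and a C13–C18 primary iodide (Cp2ZrCl2-catalysed methylalumination, ZnCl2 relay, palladium-catalysed alkenyl–alkyl Negishi coupling).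
- Diyne: (S)-citronellal supplies C7; its CH2–CHO end is dehydrated to C5≡C6 and silylated, then ozonolysis, iodide and acetylide add C11≡C12. Iodide: (S)-linalool supplies C15; silyl ether, ozonolysis, iodide, Negishi coupling with 3-bromofuran, hydroboration, iodide.
- Ring order: the furan is bought; the tetronate is the only ring closed, and it is closed last (desilylation, C5 formylation, propanoate aldol and oxidation, O-methylation, deallylation, AgNO3 5-exo-dig lactonisation, thiolate demethylation).

Key step: step 12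

Remark: commercial (S)-linalool is assumed to be of high enantiomeric purity, because the C15 configuration is carried unchanged from it.

**Step 1**
Reactants: 1 (S)-citronellal [(3S)-3,7-dimethyloct-6-enal]
Product: 3 (3S)-3,7-dimethyloct-6-en-1-yne, via alkenyl nonaflate 2 (not isolated)
Conditions: C4F9SO2F (1.2 equiv), P2-Et phosphazene base (2.5 equiv), DMF, −30 °C → rt
Reagents that add atoms: none
Why: The phosphazene base enolises the aldehyde, the enolate is O-sulfonylated to 2, and a second equivalent of base eliminates nonaflate to give the terminal alkyne (aldehyde-to-alkyne conversion through an alkenyl nonaflate, without chain extension); the methyl-bearing carbon is β to the carbonyl, is not enolised, and should keep its S configuration.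

**Step 2**
Reactants: 3 (3S)-3,7-dimethyloct-6-en-1-yne
Product: 5 [(3S)-3,7-dimethyloct-6-en-1-yn-1-yl]tri(propan-2-yl)silane, via lithium acetylide 4 (not isolated)
Conditions: n-BuLi, THF, −78 °C; i-Pr3SiOTf, −78 → 0 °C
Reagents that add atoms: triisopropylsilyl trifluoromethanesulfonate, CC(C)[Si](C(C)C)(C(C)C)OS(=O)(=O)C(F)(F)F
Why: Deprotonation of the terminal alkyne and C-silylation of the acetylide (alkyne protection) should install the hindered cap that later keeps C5≡C6 out of the carbometalation.

**Step 3**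
Reactants: 5 [(3S)-3,7-dimethyloct-6-en-1-yn-1-yl]tri(propan-2-yl)silane
Product: 7 (4S)-4-methyl-6-[tri(propan-2-yl)silyl]hex-5-yn-1-ol, via aldehyde 6 (not isolated)
Conditions: O3, CH2Cl2/MeOH, Sudan Red 7B endpoint, −78 °C; then NaBH4, −78 → 0 °C
Reagents that add atoms: ozone, [O-][O+]=O
Why: Ozone cleaves the electron-rich trisubstituted alkene much faster than the hindered silyl alkyne (chemoselective ozonolysis to a dye endpoint), and borohydride reduction in the same flask should give the primary alcohol at C10.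

**Step 4**
Reactants: 7 (4S)-4-methyl-6-[tri(propan-2-yl)silyl]hex-5-yn-1-ol
Product: 8 [(3S)-6-iodo-3-methylhex-1-yn-1-yl]tri(propan-2-yl)silane
Conditions: I2, PPh3, imidazole, CH2Cl2, 0 °C → rt
Reagents that add atoms: iodine, II
Why: Iodination of a primary alcohol through its alkoxyphosphonium salt (Appel-type reaction) is neutral and should leave the silyl alkyne and the propargylic stereocentre untouched.

**Step 5**
Reactants: 8 [(3S)-6-iodo-3-methylhex-1-yn-1-yl]tri(propan-2-yl)silane
Product: 9 [(3S)-3-methylocta-1,7-diyn-1-yl]tri(propan-2-yl)silane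
Conditions: LiC≡CH·H2NCH2CH2NH2, DMSO, 10 °C → rt
Reagents that add atoms: lithium acetylide (ethylenediamine complex), [Li]C#C
Why: SN2 alkylation of lithium acetylide by the primary iodide installs C11≡C12 as a free terminal alkyne; the triisopropylsilyl alkyne is stable to the reagent and C7–H is not acidic enough to be removed.

**Step 6**
Reactants: 10 (S)-linalool [(3S)-3,7-dimethylocta-1,6-dien-3-ol]
Product: 11 {[(3S)-3,7-dimethylocta-1,6-dien-3-yl]oxy}triethylsilane
Conditions: Et3SiOTf, 2,6-lutidine, CH2Cl2, −78 → 0 °C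
Reagents that add atoms: triethylsilyl trifluoromethanesulfonate, CC[Si](CC)(CC)OS(=O)(=O)C(F)(F)F
Why: A silyl triflate with a hindered pyridine base silylates even a tertiary allylic alcohol at low temperature (silyl ether protection) without ionising it, so C15 keeps its configuration.

**Step 7**
Reactants: 11 {[(3S)-3,7-dimethylocta-1,6-dien-3-yl]oxy}triethylsilane
Product: 13 (4S)-4-methyl-4-[(triethylsilyl)oxy]hex-5-en-1-ol, via aldehyde 12 (not isolated)
Conditions: O3, CH2Cl2/MeOH, Sudan Red 7B endpoint, −78 °C; then NaBH4, −78 → 0 °C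
Reagents that add atoms: ozone, [O-][O+]=O
Why: Chemoselective ozonolysis: the trisubstituted alkene is far more electron-rich than the vinyl group, which is deactivated and shielded by the adjacent silyloxy quaternary carbon, and reduction in the same flask should give the C18 alcohol.

**Step 8**
Reactants: 13 (4S)-4-methyl-4-[(triethylsilyl)oxy]hex-5-en-1-ol
Product: 14 triethyl{[(3S)-6-iodo-3-methylhex-1-en-3-yl]oxy}silane
Conditions: I2, PPh3, imidazole, CH2Cl2, 0 °C → rt
Reagents that add atoms: iodine, II
Why: Appel-type iodination of the primary alcohol; the tertiary oxygen is already silylated, so it cannot close a tetrahydrofuran.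

**Step 9**
Reactants: 14 triethyl{[(3S)-6-iodo-3-methylhex-1-en-3-yl]oxy}silane, 15 3-bromofuran
Product: 18 triethyl{[(3S)-6-(furan-3-yl)-3-methylhex-1-en-3-yl]oxy}silane, via alkyllithium 16 (not isolated), via alkylzinc chloride 17 (not isolated)
Conditions: t-BuLi (2.1 equiv), Et2O/pentane, −78 °C; ZnCl2, THF, −78 °C → rt; then 15, Pd(OAc)2 (2 mol%), SPhos (4 mol%), THF, rt → 45 °C
Reagents that add atoms: none
Why: Lithium–iodine exchange at −78 °C is not a radical process, so the 5-hexenyl system should not cyclise; transmetalation to zinc and Negishi sp3–sp2 coupling with 3-bromofuran under a biarylphosphine, whose fast reductive elimination outruns beta-hydride elimination, should give the 3-alkylfuran.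

**Step 10**
Reactants: 18 triethyl{[(3S)-6-(furan-3-yl)-3-methylhex-1-en-3-yl]oxy}silane
Product: 20 (3S)-6-(furan-3-yl)-3-methyl-3-[(triethylsilyl)oxy]hexan-1-ol, via B-alkyl-9-BBN borane 19 (not isolated)
Conditions: 9-BBN, THF, 0 → 50 °C; then NaOH, H2O2, 0 °C → rt
Reagents that add atoms: hydrogen peroxide, OO
Why: Anti-Markovnikov hydroboration of the monosubstituted alkene by the bulky borane (boron to terminal C13) followed by oxidation with retention (hydroboration–oxidation) should give the primary alcohol; the furan is inert to 9-BBN and to cold alkaline peroxide.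

**Step 11**
Reactants: 20 (3S)-6-(furan-3-yl)-3-methyl-3-[(triethylsilyl)oxy]hexan-1-ol
Product: 21 triethyl{[(3S)-6-(furan-3-yl)-1-iodo-3-methylhexan-3-yl]oxy}silane
Conditions: PPh3, imidazole, I2, CH2Cl2, 0 °C (alcohol added last)
Reagents that add atoms: iodine, II
Why: Appel-type iodination under buffered, non-acidic conditions that the furan and the tertiary silyl ether tolerate.

**Step 12**
Reactants: 9 [(3S)-3-methylocta-1,7-diyn-1-yl]tri(propan-2-yl)silane, 21 triethyl{[(3S)-6-(furan-3-yl)-1-iodo-3-methylhexan-3-yl]oxy}silane, 22 trimethylaluminium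
Product: 25 [(3S,7E,11S)-14-(furan-3-yl)-3,7,11-trimethyl-11-[(triethylsilyl)oxy]tetradec-7-en-1-yn-1-yl]tri(propan-2-yl)silane, via E-alkenyldimethylalane 23 (not isolated), via E-alkenylzinc chloride 24 (not isolated)
Conditions: 9 (1.3 equiv), Me3Al (2 equiv), Cp2ZrCl2 (0.25 equiv), CH2Cl2, 0 °C → rt; volatiles removed in vacuo; THF, ZnCl2, 0 °C; then 21, Pd2(dba)3 (2 mol%), PCyp3 (8 mol%), N-methylimidazole, THF/NMP, 80 °C
Reagents that add atoms: trimethylaluminium (compound 22), C[Al](C)C
Why: Cp2ZrCl2 and Me3Al form a methylzirconocene–aluminate that adds methyl and metal syn across the terminal alkyne of 9, methyl to internal C11 and metal to C12, and zirconium-to-aluminium exchange gives the E-alkenylalane 23 (zirconium-catalysed carboalumination). ZnCl2 then moves the alkenyl group to zinc (24); zerovalent palladium bearing tricyclopentylphosphine inserts into the C13–I bond of 21 by an SN2-type oxidative addition, accepts the alkenyl group by transmetalation and forms C12–C13 by reductive elimination with retention at C12, so C10 and C13 end up trans. The closest known chemistry is the zinc-relayed palladium coupling of carboalumination-derived alkenylalanes, combined with the Negishi coupling of alkenylzinc halides with unactivated primary alkyl iodides under Pd2(dba)3, PCyp3 and N-methylimidazole. No ring is closed and no stereocentre is created; C7 and C15 are remote from every bond change and come from the chiral pool. The step needs methyl at C11 and not C12 (set by the polarity and steric bias of a terminal alkyne), reaction at one alkyne only (the triisopropylsilyl cap makes C5≡C6 inert), alkenyl and not methyl transfer (excess Me3Al is evaporated before the zinc relay, and sp2 groups transmetalate faster than methyl), and coupling faster than beta-hydride elimination of the alkylpalladium (the bulky electron-rich phosphine).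

**Step 13**
Reactants: 25 [(3S,7E,11S)-14-(furan-3-yl)-3,7,11-trimethyl-11-[(triethylsilyl)oxy]tetradec-7-en-1-yn-1-yl]tri(propan-2-yl)silane
Product: 26 (4S,7E,12S)-1-(furan-3-yl)-4,8,12-trimethyltetradec-7-en-13-yn-4-ol
Conditions: Bu4NF (3 equiv), THF, 0 °C → rt
Reagents that add atoms: none
Why: Fluoride cleaves the C(sp)–Si bond and the tertiary triethylsilyl ether in one operation (fluoride desilylation), exposing the C5 alkyne terminus and the C15 alcohol.

**Step 14**
Reactants: 26 (4S,7E,12S)-1-(furan-3-yl)-4,8,12-trimethyltetradec-7-en-13-yn-4-ol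
Product: 28 (4S,8E,12S)-15-(furan-3-yl)-12-hydroxy-4,8,12-trimethylpentadec-8-en-2-ynal, via dilithium alkoxide acetylide 27 (not isolated)
Conditions: n-BuLi (2.1 equiv), THF, −78 → −40 °C; DMF, −78 → 0 °C; inverse quench into cold aq. KH2PO4/MTBE
Reagents that add atoms: N,N-dimethylformamide, CN(C)C=O
Why: Formylation of the lithium acetylide with DMF (the tertiary alkoxide is a spectator) gives the ynal carrying ring carbon C4; the inverse quench into phosphate buffer keeps the liberated dimethylamine protonated so that it can neither add to the ynal nor isomerise it at C7.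

**Step 15**
Reactants: 28 (4S,8E,12S)-15-(furan-3-yl)-12-hydroxy-4,8,12-trimethylpentadec-8-en-2-ynal, 29 prop-2-en-1-yl propanoate (allyl propanoate)
Product: 31 prop-2-en-1-yl (6S,10E,14S)-17-(furan-3-yl)-3,14-dihydroxy-2,6,10,14-tetramethylheptadec-10-en-4-ynoate (mixture at C2 and C3), via lithium ester enolate 30 (not isolated)
Conditions: 29, LiN(i-Pr)2 (3 equiv each), THF, −78 °C; then 28, −78 °C; aq. NH4Cl
Reagents that add atoms: none
Why: Aldol addition of the ester lithium enolate to the ynal carbonyl (1,2-addition is favoured at −78 °C) forms the C3–C4 bond; the two new centres arise as a mixture that does not matter, because both become sp2 in the next two steps.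

**Step 16**
Reactants: 31 prop-2-en-1-yl (6S,10E,14S)-17-(furan-3-yl)-3,14-dihydroxy-2,6,10,14-tetramethylheptadec-10-en-4-ynoate
Product: 32 prop-2-en-1-yl (6S,10E,14S)-17-(furan-3-yl)-14-hydroxy-2,6,10,14-tetramethyl-3-oxoheptadec-10-en-4-ynoate
Conditions: Dess–Martin periodinane, NaHCO3, CH2Cl2, 0 °C → rt
Reagents that add atoms: none
Why: Dess–Martin oxidation of the secondary propargylic alcohol under buffered conditions should give the alkynyl β-keto ester; the tertiary C15 alcohol cannot be oxidised.

**Step 17**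
Reactants: 32 prop-2-en-1-yl (6S,10E,14S)-17-(furan-3-yl)-14-hydroxy-2,6,10,14-tetramethyl-3-oxoheptadec-10-en-4-ynoate
Product: 34 prop-2-en-1-yl (2E,6S,10E,14S)-17-(furan-3-yl)-14-hydroxy-3-methoxy-2,6,10,14-tetramethylheptadeca-2,10-dien-4-ynoate, via caesium enolate 33 (not isolated)
Conditions: Cs2CO3, Me2SO4, DMF, 0 °C
Reagents that add atoms: dimethyl sulfate, COS(=O)(=O)OC
Why: O-alkylation of the ambident β-keto ester enolate by a hard electrophile in a dissociating solvent (enol ether formation); the free caesium enolate prefers the extended arrangement with the ketone oxygen anti to the ester, so methylation on oxygen should give mainly the E enol ether, which has the ester cis to the alkyne as the lactonisation needs.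

**Step 18**
Reactants: 34 prop-2-en-1-yl (2E,6S,10E,14S)-17-(furan-3-yl)-14-hydroxy-3-methoxy-2,6,10,14-tetramethylheptadeca-2,10-dien-4-ynoate
Product: 35 (2E,6S,10E,14S)-17-(furan-3-yl)-14-hydroxy-3-methoxy-2,6,10,14-tetramethylheptadeca-2,10-dien-4-ynoic acid
Conditions: Pd(PPh3)4 (5 mol%), morpholine, THF, 0 °C → rt; aq. NaH2PO4
Reagents that add atoms: none
Why: Zerovalent palladium ionises the allyl ester to a π-allyl complex that morpholine traps (Tsuji–Trost deallylation), freeing the acid under neutral conditions that spare the enol ether, the enyne and the C7 stereocentre.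

**Step 19**
Reactants: 35 (2E,6S,10E,14S)-17-(furan-3-yl)-14-hydroxy-3-methoxy-2,6,10,14-tetramethylheptadeca-2,10-dien-4-ynoic acid
Product: 36 (5Z)-5-[(2S,6E,10S)-13-(furan-3-yl)-10-hydroxy-2,6,10-trimethyltridec-6-en-1-ylidene]-4-methoxy-3-methylfuran-2(5H)-one
Conditions: AgNO3 (0.2 equiv), MeOH, rt, dark
Reagents that add atoms: none
Why: Silver-catalysed 5-exo-dig lactonisation of a 2-en-4-ynoic acid whose carboxyl is cis to the alkyne: the carboxylate attacks silver-activated C5 anti to the metal and protodemetalation places H on C6, so the ring oxygen and C7 end up cis (Z ylidene) and the tetronate ring is closed.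

**Step 20**
Reactants: 36 (5Z)-5-[(2S,6E,10S)-13-(furan-3-yl)-10-hydroxy-2,6,10-trimethyltridec-6-en-1-ylidene]-4-methoxy-3-methylfuran-2(5H)-one
Product: 37 (5Z)-5-[(2S,6E,10S)-13-(furan-3-yl)-10-hydroxy-2,6,10-trimethyltridec-6-en-1-ylidene]-4-hydroxy-3-methylfuran-2(5H)-one (target)
Conditions: LiSPr (5 equiv), HMPA, rt; then 1 M HCl
Reagents that add atoms: none
Why: SN2 demethylation of the vinylogous methyl carbonate by the soft thiolate gives the lithium tetronate, and acidification should release the tetronic acid without touching the ylidene geometry, the tertiary alcohol or the furan.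

**Compound list**

1 | (S)-citronellal, (3S)-3,7-dimethyloct-6-enal | O=CC[C@@H](C)CCC=C(C)C | starting material
2 | (3S)-3,7-dimethylocta-1,6-dien-1-yl nonafluorobutanesulfonate (E/Z mixture) | FC(F)(F)C(F)(F)C(F)(F)C(F)(F)S(=O)(=O)OC=C[C@@H](C)CCC=C(C)C | intermediate
3 | (3S)-3,7-dimethyloct-6-en-1-yne | C#C[C@@H](C)CCC=C(C)C | intermediate
4 | lithium (3S)-3,7-dimethyloct-6-en-1-yn-1-ide | [Li]C#C[C@@H](C)CCC=C(C)C | intermediate
5 | [(3S)-3,7-dimethyloct-6-en-1-yn-1-yl]tri(propan-2-yl)silane | CC(C)[Si](C(C)C)(C(C)C)C#C[C@@H](C)CCC=C(C)C | intermediate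
6 | (4S)-4-methyl-6-[tri(propan-2-yl)silyl]hex-5-ynal | CC(C)[Si](C(C)C)(C(C)C)C#C[C@@H](C)CCC=O | intermediate
7 | (4S)-4-methyl-6-[tri(propan-2-yl)silyl]hex-5-yn-1-ol | CC(C)[Si](C(C)C)(C(C)C)C#C[C@@H](C)CCCO | intermediate
8 | [(3S)-6-iodo-3-methylhex-1-yn-1-yl]tri(propan-2-yl)silane | CC(C)[Si](C(C)C)(C(C)C)C#C[C@@H](C)CCCI | intermediate
9 | [(3S)-3-methylocta-1,7-diyn-1-yl]tri(propan-2-yl)silane | CC(C)[Si](C(C)C)(C(C)C)C#C[C@@H](C)CCCC#C | intermediate
10 | (S)-linalool, (3S)-3,7-dimethylocta-1,6-dien-3-ol | C=C[C@@](C)(O)CCC=C(C)C | starting material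
11 | {[(3S)-3,7-dimethylocta-1,6-dien-3-yl]oxy}triethylsilane | C=C[C@@](C)(O[Si](CC)(CC)CC)CCC=C(C)C | intermediate
12 | (4S)-4-methyl-4-[(triethylsilyl)oxy]hex-5-enal | C=C[C@@](C)(O[Si](CC)(CC)CC)CCC=O | intermediate
13 | (4S)-4-methyl-4-[(triethylsilyl)oxy]hex-5-en-1-ol | C=C[C@@](C)(O[Si](CC)(CC)CC)CCCO | intermediate
14 | triethyl{[(3S)-6-iodo-3-methylhex-1-en-3-yl]oxy}silane | C=C[C@@](C)(O[Si](CC)(CC)CC)CCCI | intermediate
15 | 3-bromofuran | Brc1ccoc1 | starting material
16 | {(4S)-4-methyl-4-[(triethylsilyl)oxy]hex-5-en-1-yl}lithium | C=C[C@@](C)(O[Si](CC)(CC)CC)CCC[Li] | intermediate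
17 | chloro{(4S)-4-methyl-4-[(triethylsilyl)oxy]hex-5-en-1-yl}zinc | C=C[C@@](C)(O[Si](CC)(CC)CC)CCC[Zn]Cl | intermediate
18 | triethyl{[(3S)-6-(furan-3-yl)-3-methylhex-1-en-3-yl]oxy}silane | C=C[C@@](C)(O[Si](CC)(CC)CC)CCCc1ccoc1 | intermediate
19 | 9-[6-(furan-3-yl)-3-methyl-3-(triethylsilyloxy)hexyl]-9-borabicyclo[3.3.1]nonane (carbinol carbon as in 18) | C1CCC2CCCC1B2CC[C@@](C)(O[Si](CC)(CC)CC)CCCc1ccoc1 | intermediate
20 | (3S)-6-(furan-3-yl)-3-methyl-3-[(triethylsilyl)oxy]hexan-1-ol | OCC[C@@](C)(O[Si](CC)(CC)CC)CCCc1ccoc1 | intermediate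
21 | triethyl{[(3S)-6-(furan-3-yl)-1-iodo-3-methylhexan-3-yl]oxy}silane | ICC[C@@](C)(O[Si](CC)(CC)CC)CCCc1ccoc1 | intermediate
22 | trimethylaluminium | C[Al](C)C | starting material
23 | dimethyl{(1E,6S)-2,6-dimethyl-8-[tri(propan-2-yl)silyl]oct-1-en-7-yn-1-yl}alumane | CC(C)[Si](C(C)C)(C(C)C)C#C[C@@H](C)CCC/C(C)=C/[Al](C)C | intermediate
24 | chloro{(1E,6S)-2,6-dimethyl-8-[tri(propan-2-yl)silyl]oct-1-en-7-yn-1-yl}zinc | CC(C)[Si](C(C)C)(C(C)C)C#C[C@@H](C)CCC/C(C)=C/[Zn]Cl | intermediate
25 | [(3S,7E,11S)-14-(furan-3-yl)-3,7,11-trimethyl-11-[(triethylsilyl)oxy]tetradec-7-en-1-yn-1-yl]tri(propan-2-yl)silane | CC(C)[Si](C(C)C)(C(C)C)C#C[C@@H](C)CCC/C(C)=C/CC[C@@](C)(O[Si](CC)(CC)CC)CCCc1ccoc1 | intermediate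
26 | (4S,7E,12S)-1-(furan-3-yl)-4,8,12-trimethyltetradec-7-en-13-yn-4-ol | C#C[C@@H](C)CCC/C(C)=C/CC[C@@](C)(O)CCCc1ccoc1 | intermediate
27 | dilithium alkoxide acetylide of 26 | [Li]C#C[C@@H](C)CCC/C(C)=C/CC[C@@](C)(O[Li])CCCc1ccoc1 | intermediate
28 | (4S,8E,12S)-15-(furan-3-yl)-12-hydroxy-4,8,12-trimethylpentadec-8-en-2-ynal | O=CC#C[C@@H](C)CCC/C(C)=C/CC[C@@](C)(O)CCCc1ccoc1 | intermediate
29 | prop-2-en-1-yl propanoate | CCC(=O)OCC=C | starting material
30 | lithium enolate of prop-2-en-1-yl propanoate | C=CCOC(O[Li])=CC | intermediate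
31 | prop-2-en-1-yl (6S,10E,14S)-17-(furan-3-yl)-3,14-dihydroxy-2,6,10,14-tetramethylheptadec-10-en-4-ynoate (mixture at C2 and C3) | C=CCOC(=O)C(C)C(O)C#C[C@@H](C)CCC/C(C)=C/CC[C@@](C)(O)CCCc1ccoc1 | intermediate
32 | prop-2-en-1-yl (6S,10E,14S)-17-(furan-3-yl)-14-hydroxy-2,6,10,14-tetramethyl-3-oxoheptadec-10-en-4-ynoate (C2 epimers, partly enolised) | C=CCOC(=O)C(C)C(=O)C#C[C@@H](C)CCC/C(C)=C/CC[C@@](C)(O)CCCc1ccoc1 | intermediate
33 | caesium enolate of 32 | [Cs+].C=CCOC(=O)C(C)=C([O-])C#C[C@@H](C)CCC/C(C)=C/CC[C@@](C)(O)CCCc1ccoc1 | intermediate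
34 | prop-2-en-1-yl (2E,6S,10E,14S)-17-(furan-3-yl)-14-hydroxy-3-methoxy-2,6,10,14-tetramethylheptadeca-2,10-dien-4-ynoate | C=CCOC(=O)/C(C)=C(/OC)C#C[C@@H](C)CCC/C(C)=C/CC[C@@](C)(O)CCCc1ccoc1 | intermediate
35 | (2E,6S,10E,14S)-17-(furan-3-yl)-14-hydroxy-3-methoxy-2,6,10,14-tetramethylheptadeca-2,10-dien-4-ynoic acid | OC(=O)/C(C)=C(/OC)C#C[C@@H](C)CCC/C(C)=C/CC[C@@](C)(O)CCCc1ccoc1 | intermediate
36 | (5Z)-5-[(2S,6E,10S)-13-(furan-3-yl)-10-hydroxy-2,6,10-trimethyltridec-6-en-1-ylidene]-4-methoxy-3-methylfuran-2(5H)-one | CC1=C(OC)/C(=C/[C@@H](C)CCC/C(C)=C/CC[C@@](C)(O)CCCc2ccoc2)OC1=O | intermediate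
37 | (5Z)-5-[(2S,6E,10S)-13-(furan-3-yl)-10-hydroxy-2,6,10-trimethyltridec-6-en-1-ylidene]-4-hydroxy-3-methylfuran-2(5H)-one | CC1=C(O)/C(=C/[C@@H](C)CCC/C(C)=C/CC[C@@](C)(O)CCCc2ccoc2)OC1=O | target

**Step count and risk**

Total: 20 steps (5 to the diyne, 6 to the iodide, the coupling, 8 after it). Longest linear sequence: 15 steps, from (S)-linalool 10 to 37 (steps 6–11, 12, 13–20).

Steps most likely to fail:

1. Step 12. The alkylpalladium may lose a beta-hydride before it couples, methyl may be transferred in place of the alkenyl group, or the Lewis-acidic aluminium residues may slow the catalyst or attack the tertiary silyl ether. The fallback reverses the polarity of the two partners. It sets out from diyne 9, which is methylaluminated as in step 12 and quenched with I2 (THF, −30 °C) to give [(3S,7E)-8-iodo-3,7-dimethyloct-7-en-1-yn-1-yl]tri(propan-2-yl)silane F1. This iodide is joined by B-alkyl Suzuki–Miyaura coupling (PdCl2(dppf), AsPh3, Cs2CO3, DMF/THF/H2O, rt) to borane 19, made from alkene 18 and 9-BBN as in the first half of step 10. The fallback returns to the route at 25, and the oxidation of step 10 and step 11 are then not needed.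

2. Step 17. The enolate may be methylated on carbon, or on oxygen with the ester cis to the methoxy group, and that isomer cannot lactonise. The fallback avoids the enol ether altogether and sets out from aldol 31. Deallylation (Pd(PPh3)4, morpholine, THF) should give (6S,10E,14S)-17-(furan-3-yl)-3,14-dihydroxy-2,6,10,14-tetramethylheptadec-10-en-4-ynoic acid F2. AgNO3-catalysed 5-exo-dig cycloisomerisation of this 4-alkynoic acid, in which C4 is sp3 and no alkene geometry is required, should give (5Z)-5-[(2S,6E,10S)-13-(furan-3-yl)-10-hydroxy-2,6,10-trimethyltridec-6-en-1-ylidene]-4-hydroxy-3-methyloxolan-2-one F3. Dess–Martin oxidation of its C4 carbinol gives the β-keto lactone, which is the tetronic acid. The fallback returns at 37 and also bypasses steps 18 to 20.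

3. Step 1. The aldehyde enolate may undergo aldol condensation before it is sulfonylated, or the alkenyl nonaflate may lose the C7 hydrogen (1,4-elimination to an allene, or propargyl–allenyl isomerisation), which would erase the stereocentre. The fallback removes C1 and adds a new carbon, and sets out from 1. Proline-catalysed α-aminoxylation with nitrosobenzene and reduction in the same flask (NaBH4) gives (3S)-3,7-dimethyl-2-[(phenylamino)oxy]oct-6-en-1-ol F4. N–O cleavage (Zn, AcOH) gives (3S)-3,7-dimethyloct-6-ene-1,2-diol F5, and glycol cleavage (NaIO4, THF/H2O) gives (2S)-2,6-dimethylhept-5-enal F6. Seyferth–Gilbert homologation with the Ohira–Bestmann reagent (K2CO3, MeOH, 0 °C) then returns to the route at 3.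

**Further compounds**

F1 | step 12 | [(3S,7E)-8-iodo-3,7-dimethyloct-7-en-1-yn-1-yl]tri(propan-2-yl)silane | CC(C)[Si](C(C)C)(C(C)C)C#C[C@@H](C)CCC/C(C)=C/I
F2 | step 17 | (6S,10E,14S)-17-(furan-3-yl)-3,14-dihydroxy-2,6,10,14-tetramethylheptadec-10-en-4-ynoic acid | OC(=O)C(C)C(O)C#C[C@@H](C)CCC/C(C)=C/CC[C@@](C)(O)CCCc1ccoc1
F3 | step 17 | (5Z)-5-[(2S,6E,10S)-13-(furan-3-yl)-10-hydroxy-2,6,10-trimethyltridec-6-en-1-ylidene]-4-hydroxy-3-methyloxolan-2-one | CC1C(O)/C(=C/[C@@H](C)CCC/C(C)=C/CC[C@@](C)(O)CCCc2ccoc2)OC1=O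
F4 | step 1 | (3S)-3,7-dimethyl-2-[(phenylamino)oxy]oct-6-en-1-ol | OCC(ONc1ccccc1)[C@@H](C)CCC=C(C)C
F5 | step 1 | (3S)-3,7-dimethyloct-6-ene-1,2-diol | OCC(O)[C@@H](C)CCC=C(C)C
F6 | step 1 | (2S)-2,6-dimethylhept-5-enal | O=C[C@@H](C)CCC=C(C)C
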